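A direct plan would close both rings at once by an intramolecular Buchner reaction: a carbene generated with dirhodium tetraacetate from the aryl-tethered diazoketone A1 would add to the anisole ring and ring-expand to the methoxy trienone A2.
Its weakest steps would be: (a) this carbene addition and ring expansion, because the quaternary C1 would rest only on a conformational preference of the tether, while attack at the other ortho carbon, C–H insertion and ylide formation would compete;
(b) the erasure of the C2 ketone of A2 (reduction, xanthate formation, radical deoxygenation), three steps that would add no complexity and would exist only because the diazo group needed a carbonyl group;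
(c) the late setting of C10 by epoxidation of the dienone A3 and reductive vinylogous epoxide opening, which would leave the face and the site of oxidation to a remote methyl group on precious material, after C5 had been left to a kinetic protonation.

Plan of the new route. The retrosynthesis cuts the two esters (C10–OAc, then C6–O–aroyl), then C4–isopropyl (organometallic addition to a cyclopentanone), then C6–O and C5–H (conjugate borylation of the enone C4(=O)–C5=C6).
It then cuts C1–C10 together with C6–C8 by a retro-Cope step to a cis-dialkenylcyclopropane, then C7 (cyclopropanation) and C5–C6 (sp2–sp2 coupling).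
The feature that allows this: in the seven-membered ring, C8=C9 and (at the enone oxidation level) C5=C6 are 1,4 to each other across C7, and the adjacent sp3 atoms C1 (quaternary) and C10 (oxygen-bearing) lie between them. This is exactly the pattern left by a divinylcyclopropane rearrangement.
Ring order: the five-membered ring is bought as a cyclopentenone, the three-membered ring comes from an asymmetric cyclopropanation, and the seven-membered ring arises by ring expansion.
No carbene is used and no extra ketone has to be deleted. C1 and C10 are set in one stereospecific event, and the C10 oxygen arrives with the ring.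

Key step: step 5

Remark: daucane numbering is used throughout, also for precursors (C1 methyl-bearing ring-fusion carbon, C4 carbinol carbon, C5 ring-fusion CH, C6 to C10 the other seven-ring carbons, α the face of H-5). 2-Bromo-3-methylcyclopent-2-en-1-one is assumed to be commercial.

Step 1
Reactants: 1 prop-2-yn-1-ol; 2 2-bromo-3-methylcyclopent-2-en-1-one
Product: 5 2-[(1Z)-3-hydroxy-2-methylprop-1-en-1-yl]-3-methylcyclopent-2-en-1-one, via alkenylmagnesium alkoxide 3 (not isolated), via alkenylzinc chloride 4 (not isolated)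
Conditions: 1, MeMgBr (2.5 equiv), CuI (10 mol %), Et2O, −10 °C → rt; ZnCl2, THF, 0 °C; then 2, Pd(OAc)2/SPhos (cat.), THF, rt → 50 °C; aq NH4Cl
Reagents that add atoms: methylmagnesium bromide, C[Mg]Br
Why: Copper-catalysed anti-carbomagnesiation of the propargylic alkoxide should give the chelated (Z)-alkenylmagnesium 3 regio- and stereospecifically, and after transmetalation to zinc a Negishi coupling with the α-bromoenone keeps this geometry, so that the hydroxymethyl group and the enone ring are cis on the new trisubstituted alkene; the alkenylzinc does not add to the ketone.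

Step 2
Reactants: 5 2-[(1Z)-3-hydroxy-2-methylprop-1-en-1-yl]-3-methylcyclopent-2-en-1-one
Product: 6 2-[(1R,2S)-2-(hydroxymethyl)-2-methylcyclopropyl]-3-methylcyclopent-2-en-1-one
Conditions: Et2Zn, CH2I2, DME, CH2Cl2, −10 °C (gives Zn(CH2I)2·DME); then 5 and (4R,5R)-2-butyl-N,N,N′,N′-tetramethyl-1,3,2-dioxaborolane-4,5-dicarboxamide (1.2 equiv), CH2Cl2, −10 °C → rt
Reagents that add atoms: diiodomethane, ICI
Why: Charette asymmetric Simmons–Smith cyclopropanation: the zinc alkoxide bound to the chiral dioxaborolane delivers CH2 (C7) to one face of the allylic alkene (the ligand enantiomer that turns cinnamyl alcohol into the (1S,2S)-cyclopropylmethanol is the one needed), the syn addition keeps the hydroxymethyl group cis to the cyclopentenone, and the electron-poor, undirected enone double bond is left alone.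

Step 3
Reactants: 6 2-[(1R,2S)-2-(hydroxymethyl)-2-methylcyclopropyl]-3-methylcyclopent-2-en-1-one
Product: 7 (1S,2R)-1-methyl-2-(2-methyl-5-oxocyclopent-1-en-1-yl)cyclopropane-1-carbaldehyde
Conditions: Dess–Martin periodinane, NaHCO3, CH2Cl2, 0 °C; crude 7 used at once
Reagents that add atoms: none
Why: Dess–Martin oxidation of the neopentyl primary alcohol, run cold and buffered because a cis-2-alkenylcyclopropanecarbaldehyde can undergo retro-Claisen rearrangement to a dihydrooxepine on warming; the aldehyde has no α-hydrogen, so the cyclopropane stereocentres cannot epimerise.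

Step 4
Reactants: 7 (1S,2R)-1-methyl-2-(2-methyl-5-oxocyclopent-1-en-1-yl)cyclopropane-1-carbaldehyde; 8 2-(dichloromethyl)-4,4,5,5-tetramethyl-1,3,2-dioxaborolane
Product: 9 3-methyl-2-{(1R,2R)-2-methyl-2-[(E)-2-(4,4,5,5-tetramethyl-1,3,2-dioxaborolan-2-yl)ethenyl]cyclopropyl}cyclopent-2-en-1-one
Conditions: CrCl2 (8 equiv), LiI (4 equiv), 8 (2 equiv), THF, rt; filtration through silica at rt, no heating
Reagents that add atoms: none
Why: Takai–Utimoto olefination with the geminal dichromium reagent formed from 8 should give the E-alkenylboronate with high selectivity; divalent chromium attacks the aldehyde and not the enone, and a work-up at room temperature keeps the cis-dialkenylcyclopropane from rearranging early.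

Step 5
Reactants: 9 3-methyl-2-{(1R,2R)-2-methyl-2-[(E)-2-(4,4,5,5-tetramethyl-1,3,2-dioxaborolan-2-yl)ethenyl]cyclopropyl}cyclopent-2-en-1-one
Product: 11 (3aS,4R)-4-hydroxy-3a,6-dimethyl-3,3a,4,7-tetrahydroazulen-1(2H)-one, via allylboronate 10 (not isolated)
Conditions: toluene (0.02 M, degassed), 90 °C; then NaBO3·4H2O, THF/H2O, 0 °C → rt
Reagents that add atoms: sodium perborate tetrahydrate, [Na+].[Na+].O[B-]1(O)OO[B-](O)(O)OO1.O.O.O.O.O.O
Why: Thermal [3,3]-sigmatropic (Cope) rearrangement of a cis-1,2-dialkenylcyclopropane through the boat transition state, in which the cyclopropane bond C6–C8 breaks as C1–C10 forms and the ring double bonds C5=C6 and C8=C9 appear; the closest known reaction type is the divinylcyclopropane–cycloheptadiene rearrangement used to fuse seven-membered rings onto cyclic enones. The seven-membered ring closes by this concerted expansion of the three-membered ring (C7 is the former cyclopropane CH2), not by cyclisation of a chain, and the five-membered ring is carried through unchanged. Both new stereocentres arise in the same event by transfer of the cyclopropane configuration fixed in step 2: the enone can stack on the borylvinyl group on one face only, the C1 methyl is the inward (Z) substituent and the boryl group the outward (E) substituent, so boron at C10 ends trans to the methyl group at C1. The step needs the E-alkenylboronate of step 4 and the cis cyclopropane of step 2; the inward methyl group raises the barrier, hence 90 °C where the parent system rearranges near room temperature, which should still lie below the temperature of one-centre epimerisation of the cyclopropane. Perborate then oxidises the allylic C–B bond with retention and without allylic transposition, faster than it epoxidises the enone, to give the 10α-alcohol.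

Step 6
Reactants: 11 (3aS,4R)-4-hydroxy-3a,6-dimethyl-3,3a,4,7-tetrahydroazulen-1(2H)-one
Product: 12 (3aS,4R)-4-[(tert-butyldimethylsilyl)oxy]-3a,6-dimethyl-3,3a,4,7-tetrahydroazulen-1(2H)-one
Conditions: TBSOTf, 2,6-lutidine, CH2Cl2, −78 → 0 °C
Reagents that add atoms: tert-butyldimethylsilyl trifluoromethanesulfonate, CC(C)(C)[Si](C)(C)OS(=O)(=O)C(F)(F)F
Why: Silyl triflate silylation of the hindered allylic alcohol while it is the only hydroxyl group, so that the C10 and C6 oxygens are told apart by the order in which they appear and not by a selective acylation later.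

Step 7
Reactants: 12 (3aS,4R)-4-[(tert-butyldimethylsilyl)oxy]-3a,6-dimethyl-3,3a,4,7-tetrahydroazulen-1(2H)-one
Product: 14 (3aS,4R,8S,8aS)-4-[(tert-butyldimethylsilyl)oxy]-8-hydroxy-3a,6-dimethyl-3,3a,4,7,8,8a-hexahydroazulen-1(2H)-one, via boryl ketone 13 (not isolated)
Conditions: B2pin2 (1.2 equiv), CuCl (5 mol %), Xantphos (5 mol %), NaOt-Bu (10 mol %), MeOH (2 equiv), THF, rt; then NaBO3·4H2O, THF/H2O, 0 °C → rt
Reagents that add atoms: sodium perborate tetrahydrate, [Na+].[Na+].O[B-]1(O)OO[B-](O)(O)OO1.O.O.O.O.O.O
Why: Copper-catalysed conjugate borylation of the exocyclic enone (the only electron-poor alkene) followed by stereoretentive C–B oxidation; borylcopper should add to C6 on the α face, away from the C1 methyl group that stands over the β face of the enone, and methanol should protonate the copper enolate at C5 on the same face to give the trans-fused 5αH ketone.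

Step 8
Reactants: 14 (3aS,4R,8S,8aS)-4-[(tert-butyldimethylsilyl)oxy]-8-hydroxy-3a,6-dimethyl-3,3a,4,7,8,8a-hexahydroazulen-1(2H)-one
Product: 15 (1R,3aS,4R,8S,8aS)-4-[(tert-butyldimethylsilyl)oxy]-3a,6-dimethyl-1-(propan-2-yl)-1,2,3,3a,4,7,8,8a-octahydroazulene-1,8-diol
Conditions: i-PrMgCl (4 equiv), CeCl3 (4 equiv, dried), THF, −78 → −20 °C; aq NH4Cl
Reagents that add atoms: isopropylmagnesium chloride, CC(C)[Mg]Cl
Why: Organocerium 1,2-addition to the cyclopentanone from the α face, anti to the C5–C6 bond and to the 1,3-related axial C1 methyl group, sets C4 with the hydroxyl group β; the cerium reagent suppresses enolisation, β-hydride reduction and retro-aldol cleavage of the metal aldolate.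

Step 9
Reactants: 15 (1R,3aS,4R,8S,8aS)-4-[(tert-butyldimethylsilyl)oxy]-3a,6-dimethyl-1-(propan-2-yl)-1,2,3,3a,4,7,8,8a-octahydroazulene-1,8-diol; 16 4-methoxybenzoyl chloride
Product: 17 (1R,3aS,4R,8S,8aS)-4-[(tert-butyldimethylsilyl)oxy]-1-hydroxy-3a,6-dimethyl-1-(propan-2-yl)-1,2,3,3a,4,7,8,8a-octahydroazulen-8-yl 4-methoxybenzoate
Conditions: Et3N, DMAP, CH2Cl2, rt → 40 °C
Reagents that add atoms: none
Why: DMAP-catalysed acyl transfer to the only secondary hydroxyl group (C6); the tertiary C4 alcohol is too hindered to be acylated under these conditions.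

Step 10
Reactants: 17 (1R,3aS,4R,8S,8aS)-4-[(tert-butyldimethylsilyl)oxy]-1-hydroxy-3a,6-dimethyl-1-(propan-2-yl)-1,2,3,3a,4,7,8,8a-octahydroazulen-8-yl 4-methoxybenzoate
Product: 18 (1R,3aS,4R,8S,8aS)-1,4-dihydroxy-3a,6-dimethyl-1-(propan-2-yl)-1,2,3,3a,4,7,8,8a-octahydroazulen-8-yl 4-methoxybenzoate
Conditions: HF·pyridine, pyridine, THF, 0 °C → rt
Reagents that add atoms: none
Why: Fluoride cleavage of the silyl ether under buffered, non-basic conditions, which should leave the aroyl ester, the tertiary alcohol and the allylic system intact and cannot cause base-induced acyl migration.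

Step 11
Reactants: 18 (1R,3aS,4R,8S,8aS)-1,4-dihydroxy-3a,6-dimethyl-1-(propan-2-yl)-1,2,3,3a,4,7,8,8a-octahydroazulen-8-yl 4-methoxybenzoate
Product: 19 (1R,3aS,4R,8S,8aS)-4-(acetyloxy)-1-hydroxy-3a,6-dimethyl-1-(propan-2-yl)-1,2,3,3a,4,7,8,8a-octahydroazulen-8-yl 4-methoxybenzoate (CNP0256979.2)
Conditions: Ac2O, DMAP, pyridine, CH2Cl2, rt
Reagents that add atoms: acetic anhydride, CC(=O)OC(C)=O
Why: DMAP-catalysed acetylation of the one remaining secondary (allylic, C10) hydroxyl group; the tertiary C4 alcohol does not react, as in step 9.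

**Compound list**

1 | prop-2-yn-1-ol | C#CCO | starting material
2 | 2-bromo-3-methylcyclopent-2-en-1-one | CC1=C(Br)C(=O)CC1 | starting material
3 | bromomagnesium (2Z)-3-(bromomagnesio)-2-methylprop-2-en-1-olate | C/C(CO[Mg]Br)=C/[Mg]Br | intermediate
4 | bromomagnesium (2Z)-3-(chlorozincio)-2-methylprop-2-en-1-olate | C/C(CO[Mg]Br)=C/[Zn]Cl | intermediate
5 | 2-[(1Z)-3-hydroxy-2-methylprop-1-en-1-yl]-3-methylcyclopent-2-en-1-one | O=C1CCC(C)=C1/C=C(/C)CO | intermediate
6 | 2-[(1R,2S)-2-(hydroxymethyl)-2-methylcyclopropyl]-3-methylcyclopent-2-en-1-one (hydroxymethyl cis to the cyclopentenone) | O=C1CCC(C)=C1[C@@H]2C[C@]2(C)CO | intermediate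
7 | (1S,2R)-1-methyl-2-(2-methyl-5-oxocyclopent-1-en-1-yl)cyclopropane-1-carbaldehyde | O=C1CCC(C)=C1[C@@H]2C[C@]2(C)C=O | intermediate
8 | 2-(dichloromethyl)-4,4,5,5-tetramethyl-1,3,2-dioxaborolane | ClC(Cl)B1OC(C)(C)C(C)(C)O1 | starting material
9 | 3-methyl-2-{(1R,2R)-2-methyl-2-[(E)-2-(4,4,5,5-tetramethyl-1,3,2-dioxaborolan-2-yl)ethenyl]cyclopropyl}cyclopent-2-en-1-one (the two alkenyl groups cis) | O=C1CCC(C)=C1[C@@H]2C[C@]2(C)/C=C/B3OC(C)(C)C(C)(C)O3 | intermediate
10 | (3aR,4R)-3a,6-dimethyl-4-(4,4,5,5-tetramethyl-1,3,2-dioxaborolan-2-yl)-3,3a,4,7-tetrahydroazulen-1(2H)-one (boron at C10 α, trans to the C1 methyl) | O=C1CC[C@]2(C)[C@H](B3OC(C)(C)C(C)(C)O3)C=C(C)CC=C12 | intermediate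
11 | (3aS,4R)-4-hydroxy-3a,6-dimethyl-3,3a,4,7-tetrahydroazulen-1(2H)-one (10α-hydroxy dienone without the isopropyl group) | O=C1CC[C@]2(C)[C@H](O)C=C(C)CC=C12 | intermediate
12 | (3aS,4R)-4-[(tert-butyldimethylsilyl)oxy]-3a,6-dimethyl-3,3a,4,7-tetrahydroazulen-1(2H)-one | O=C1CC[C@]2(C)[C@H](O[Si](C)(C)C(C)(C)C)C=C(C)CC=C12 | intermediate
13 | (3aS,4R,8S,8aR)-4-[(tert-butyldimethylsilyl)oxy]-3a,6-dimethyl-8-(4,4,5,5-tetramethyl-1,3,2-dioxaborolan-2-yl)-3,3a,4,7,8,8a-hexahydroazulen-1(2H)-one (boron at C6 α, H-5 α) | CC1(C)OB(OC1(C)C)[C@H]2CC(C)=C[C@@H](O[Si](C)(C)C(C)(C)C)[C@@]3(C)CCC(=O)[C@H]23 | intermediate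
14 | (3aS,4R,8S,8aS)-4-[(tert-butyldimethylsilyl)oxy]-8-hydroxy-3a,6-dimethyl-3,3a,4,7,8,8a-hexahydroazulen-1(2H)-one (6α-hydroxy, 5αH, trans-fused) | O[C@H]1CC(C)=C[C@@H](O[Si](C)(C)C(C)(C)C)[C@@]2(C)CCC(=O)[C@H]12 | intermediate
15 | (1R,3aS,4R,8S,8aS)-4-[(tert-butyldimethylsilyl)oxy]-3a,6-dimethyl-1-(propan-2-yl)-1,2,3,3a,4,7,8,8a-octahydroazulene-1,8-diol (10α-silyloxy-5αH-dauc-8-ene-4β,6α-diol) | O[C@H]1CC(C)=C[C@@H](O[Si](C)(C)C(C)(C)C)[C@@]2(C)CC[C@@](O)(C(C)C)[C@H]12 | intermediate
16 | 4-methoxybenzoyl chloride | COc1ccc(C(Cl)=O)cc1 | starting material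
17 | (1R,3aS,4R,8S,8aS)-4-[(tert-butyldimethylsilyl)oxy]-1-hydroxy-3a,6-dimethyl-1-(propan-2-yl)-1,2,3,3a,4,7,8,8a-octahydroazulen-8-yl 4-methoxybenzoate | COc1ccc(C(=O)O[C@H]2CC(C)=C[C@@H](O[Si](C)(C)C(C)(C)C)[C@@]3(C)CC[C@@](O)(C(C)C)[C@H]23)cc1 | intermediate
18 | (1R,3aS,4R,8S,8aS)-1,4-dihydroxy-3a,6-dimethyl-1-(propan-2-yl)-1,2,3,3a,4,7,8,8a-octahydroazulen-8-yl 4-methoxybenzoate (6α-(4-methoxybenzoyloxy)-5αH-dauc-8-ene-4β,10α-diol) | COc1ccc(C(=O)O[C@H]2CC(C)=C[C@@H](O)[C@@]3(C)CC[C@@](O)(C(C)C)[C@H]23)cc1 | intermediate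
19 | (1R,3aS,4R,8S,8aS)-4-(acetyloxy)-1-hydroxy-3a,6-dimethyl-1-(propan-2-yl)-1,2,3,3a,4,7,8,8a-octahydroazulen-8-yl 4-methoxybenzoate (10α-acetoxy-4β-hydroxy-6α-(4-methoxybenzoyloxy)-5αH-dauc-8-ene, CNP0256979.2) | COc1ccc(C(=O)O[C@H]2CC(C)=C[C@@H](OC(C)=O)[C@@]3(C)CC[C@@](O)(C(C)C)[C@H]23)cc1 | target

Total step count: 11. Longest linear sequence: 11 steps (from 1 and 2 to 19).

Steps most likely to fail:

Step 5. The inward methyl group at the C1 terminus may slow the rearrangement so much that, at the temperature then needed, 1,3-boron shift or carbonyl allylation by the allylboronate 10 and cis-to-trans isomerisation of the cyclopropane erode C10 and C1. The fallback sets out from 9 and comes back at 11 and puts the oxygen on the alkene before the rearrangement. KHF2 would convert 9 into the potassium (E)-alkenyltrifluoroborate F1. A Chan–Lam coupling with acetic acid mediated by Cu(OAc)2 would give, with retention of the alkene geometry, the (E)-enol acetate F2. Its Cope rearrangement would deliver the thermally robust allylic 10α-acetate F3 with no allylboron intermediate, and methanolysis (K2CO3, MeOH) would return 11.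

Step 7. Here C6 and C5 are set in two separate events, and the seven-membered ring, which is folded toward the α face, may direct the boryl group to the β face or allow the enolate to be protonated from the β face (cis ring fusion). The fallback sets out from 12 and comes back at 14 and replaces the conjugate addition by one concerted syn addition. Ketalisation of 12 with 1,2-bis(trimethylsilyloxy)ethane and TMSOTf at −78 °C (conditions that do not move the double bond) would give the dioxolane F4. Hydroboration with 9-BBN and perborate work-up would add H to C5 and OH to C6 from the same face, opposite to the C1 methyl group, to give the ketal alcohol F5; the C8=C9 bond is shielded by the silyloxy-bearing C10. Mild hydrolysis (PPTS, acetone/H2O) would return 14 without an enolate ever having been formed at C5.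

Step 8. The hindered, enolisable β-hydroxy ketone may be reduced by β-hydride transfer from the isopropyl reagent, or merely deprotonated, or cleaved by retro-aldol reaction instead of being alkylated. The fallback sets out from 14 and comes back at 15. Isopropenylmagnesium bromide with CeCl3 (a nucleophile that has no transferable β-hydride and is smaller) would give the isopropenyl carbinol F6 on the same α face, and hydrogenation with RhCl(PPh3)3 would then saturate the 1,1-disubstituted alkene in preference to the trisubstituted ring alkene to give 15.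

**Further compounds**

F1 | step 5 | potassium trifluoro{(E)-2-[(1R,2R)-1-methyl-2-(2-methyl-5-oxocyclopent-1-en-1-yl)cyclopropyl]ethenyl}borate | O=C1CCC(C)=C1[C@@H]2C[C@]2(C)/C=C/[B-](F)(F)F.[K+]
F2 | step 5 | (E)-2-[1-methyl-2-(2-methyl-5-oxocyclopent-1-en-1-yl)cyclopropyl]ethenyl acetate (the enol acetate analogue of 9, same configuration) | O=C1CCC(C)=C1[C@@H]2C[C@]2(C)/C=C/OC(C)=O
F3 | step 5 | (3aS,4R)-3a,6-dimethyl-1-oxo-1,2,3,3a,4,7-hexahydroazulen-4-yl acetate | O=C1CC[C@]2(C)[C@H](OC(C)=O)C=C(C)CC=C12
F4 | step 7 | ethylene ketal (spiro-1,3-dioxolane at C4) of 12 | C1COC2(O1)CC[C@]3(C)[C@H](O[Si](C)(C)C(C)(C)C)C=C(C)CC=C23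
F5 | step 7 | ethylene ketal (spiro-1,3-dioxolane at C4) of 14 | O[C@H]1CC(C)=C[C@@H](O[Si](C)(C)C(C)(C)C)[C@@]2(C)CCC3(OCCO3)[C@H]12
F6 | step 8 | isopropenyl analogue of 15 (prop-1-en-2-yl in place of propan-2-yl at C4) | O[C@H]1CC(C)=C[C@@H](O[Si](C)(C)C(C)(C)C)[C@@]2(C)CC[C@@](O)(C(C)=C)[C@H]12
A1 | direct plan | (5R)-2-diazo-5-(2-methoxy-4-methylphenyl)-6-methyl-5-(triethylsilyloxy)heptan-3-one | CC(=[N+]=[N-])C(=O)C[C@@](O[Si](CC)(CC)CC)(C(C)C)c1ccc(C)cc1OC
A2 | direct plan | 6-methoxy-4β-(triethylsilyloxy)dauca-5,7,9-trien-2-one | CC1=CC(OC)=C2[C@](O[Si](CC)(CC)CC)(C(C)C)CC(=O)[C@]2(C)C=C1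
A3 | direct plan | 4β-(triethylsilyloxy)-5αH-dauca-7,9-dien-6-one | O=C1C=C(C)C=C[C@@]2(C)CC[C@@](O[Si](CC)(CC)CC)(C(C)C)[C@H]12
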